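**Retrosynthetic overview** (guaiane numbering)
- Target ⇐ its phenol O-acetate (aminolysis). The skipped 1(10),3-diene and C5–H ⇐ oxazaborolidine-controlled reductive 1,3-transposition of a dienone tosylhydrazone (proposed new step).
- Guaia-1(10),4-dien-3-one ⇐ rhodium-catalysed allenic Pauson–Khand-type cyclocarbonylation of an acyclic allenyne ester. The seven-membered ring closes first (C5–C1) and the five-membered ring second (CO insertion), both in one step.
- Allenyne ester ⇐ acylation with O-acetylvanilloyl chloride of a homoallenyl alcohol ⇐ homoallenylboration of (R)-2-isopropylhex-4-ynal with a 2-boryl-1,3-diene (sets C8).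
- Aldehyde ⇐ Evans alkylation of an N-isovaleryl oxazolidinone with 1-bromobut-2-yne (sets C7); dienylboronate ⇐ ethylene–alkyne metathesis of a propynylboronate.

Assumption: bicyclic compounds are named with guaiane numbering (five-membered ring C1–C5, seven-membered ring C1, C5–C10, methyls on C4 and C10, isopropyl on C7, oxygen on C8); prop-1-ynylboronic acid pinacol ester and 4-acetoxy-3-methoxybenzoic acid are taken as catalogue compounds.

**Route**

Step 1
Reactants: 1 (4R)-4-benzyl-1,3-oxazolidin-2-one; 2 3-methylbutanoyl chloride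
Product: 4 (4R)-4-benzyl-3-(3-methylbutanoyl)-1,3-oxazolidin-2-one, via N-lithio oxazolidinone 3 (not isolated)
Conditions: n-BuLi, THF, −78 °C; then 2, −78 → 0 °C
Reagents that add atoms: none
Why: N-acylation of the lithium amide of the Evans auxiliary by the acid chloride; no stereocentre is formed or touched.

Step 2
Reactants: 4 (4R)-4-benzyl-3-(3-methylbutanoyl)-1,3-oxazolidin-2-one; 5 1-bromobut-2-yne
Product: 7 (4R)-4-benzyl-3-[(2R)-2-(propan-2-yl)hex-4-ynoyl]-1,3-oxazolidin-2-one, via sodium Z-enolate 6 (not isolated)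
Conditions: NaN(SiMe3)2, THF, −78 °C; then 5, −78 → −40 °C
Reagents that add atoms: none
Why: Evans asymmetric alkylation: the chelated sodium Z-enolate is attacked by the reactive propargylic bromide on the face opposite the C4 benzyl group, which sets the new α-centre (later C7) as R.

Step 3
Reactants: 7 (4R)-4-benzyl-3-[(2R)-2-(propan-2-yl)hex-4-ynoyl]-1,3-oxazolidin-2-one
Product: 8 (2R)-2-(propan-2-yl)hex-4-yn-1-ol
Conditions: LiBH4, H2O (1.1 equiv), Et2O, 0 °C
Reagents that add atoms: none
Why: reductive cleavage of the imide by LiBH4 at the exocyclic carbonyl gives the primary alcohol without epimerising the α-centre or reducing the alkyne, and returns the auxiliary.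

Step 4
Reactants: 8 (2R)-2-(propan-2-yl)hex-4-yn-1-ol
Product: 9 (2R)-2-(propan-2-yl)hex-4-ynal
Conditions: Dess–Martin periodinane, CH2Cl2, 0 → 23 °C; used at once
Reagents that add atoms: none
Why: Dess–Martin oxidation is non-basic and cold, so the α-branched aldehyde forms without epimerisation.

Step 5
Reactants: 10 4,4,5,5-tetramethyl-2-(prop-1-yn-1-yl)-1,3,2-dioxaborolane
Product: 11 4,4,5,5-tetramethyl-2-(3-methylbuta-1,3-dien-2-yl)-1,3,2-dioxaborolane
Conditions: RuCl2(=CHPh)(H2IMes)(PCy3) (second-generation Grubbs catalyst, 5 mol %), ethylene (4 bar), CH2Cl2, 40 °C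
Reagents that add atoms: ethylene, C=C
Why: ethylene–alkyne cross (enyne) metathesis: the ruthenium methylidene adds across the alkynylboronate and the vinylcarbene is turned over by ethylene, placing one CH2 on each former alkyne carbon to give the 2-boryl-1,3-diene.

Step 6
Reactants: 9 (2R)-2-(propan-2-yl)hex-4-ynal; 11 4,4,5,5-tetramethyl-2-(3-methylbuta-1,3-dien-2-yl)-1,3,2-dioxaborolane
Product: 13 (5S,6R)-3-methyl-6-(propan-2-yl)deca-1,2-dien-8-yn-5-ol, via pinacol borate ester 12 (not isolated)
Conditions: 11 (1.5 equiv), (S)-3,3'-bis(2,4,6-triisopropylphenyl)-1,1'-binaphthyl-2,2'-diyl hydrogen phosphate [(S)-TRIP, 10 mol %], 4 Å MS, toluene, −30 → 23 °C; aq. NaHCO3 work-up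
Reagents that add atoms: none
Why: homoallenylboration, an allylboration by the B–C(=CH2)–C(CH3)=CH2 unit through a closed chair transition state in which the boron-bearing carbon becomes the central allene carbon; the chiral phosphoric acid activates the boronate by hydrogen bonding and directs attack to the aldehyde Si face (the mirror-image acid sends allylboronates to the Re face), overriding the weak Felkin–Anh bias and setting the carbinol centre (later C8) as S.

Step 7
Reactants: 14 4-acetoxy-3-methoxybenzoic acid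
Product: 15 4-acetoxy-3-methoxybenzoyl chloride
Conditions: (COCl)2, DMF (cat.), CH2Cl2, 0 → 23 °C; evaporate
Reagents that add atoms: oxalyl chloride, ClC(=O)C(=O)Cl
Why: Vilsmeier-type activation converts the acid into the acid chloride while the aryl acetate is inert.

Step 8
Reactants: 13 (5S,6R)-3-methyl-6-(propan-2-yl)deca-1,2-dien-8-yn-5-ol; 15 4-acetoxy-3-methoxybenzoyl chloride
Product: 16 (5S,6R)-3-methyl-6-(propan-2-yl)deca-1,2-dien-8-yn-5-yl 4-acetoxy-3-methoxybenzoate
Conditions: pyridine, DMAP (10 mol %), CH2Cl2, 0 → 23 °C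
Reagents that add atoms: none
Why: DMAP-catalysed acylation of the secondary alcohol by the acid chloride; the carbinol C–O bond is not broken, so configuration is retained, and the ester protects the C8 oxygen for the rest of the route.

Step 9
Reactants: 16 (5S,6R)-3-methyl-6-(propan-2-yl)deca-1,2-dien-8-yn-5-yl 4-acetoxy-3-methoxybenzoate
Product: 17 (7R,8S)-3-oxoguaia-1(10),4-dien-8-yl 4-acetoxy-3-methoxybenzoate
Conditions: [Rh(CO)2Cl]2 (5 mol %), CO (1 atm), toluene (0.02 M), 90 °C
Reagents that add atoms: carbon monoxide, [C-]#[O+]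
Why: allenic Pauson–Khand-type [2+2+1] cyclocarbonylation: at rhodium the alkyne couples with the distal π-bond of the allene (closing the seven-membered ring through C5–C1), CO inserts and reductive elimination closes the cyclopentenone; a four-atom tether with a methyl-substituted allene is the established substrate type for bicyclo[5.3.0] dienones, no β-hydrogen is available for an Alder-ene escape, and no stereocentre is formed or touched.

Step 10
Reactants: 17 (7R,8S)-3-oxoguaia-1(10),4-dien-8-yl 4-acetoxy-3-methoxybenzoate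
Product: 18 (3E,7R,8S)-3-[2-(4-methylbenzenesulfonyl)hydrazinylidene]guaia-1(10),4-dien-8-yl 4-acetoxy-3-methoxybenzoate
Conditions: TsNHNH2 (1.1 equiv), PPTS (5 mol %), 4 Å MS, THF, 45 °C
Reagents that add atoms: 4-methylbenzenesulfonohydrazide, Cc1ccc(cc1)S(=O)(=O)NN
Why: acid-catalysed hydrazone condensation gives the E-isomer (N–N bond turned away from the C4 methyl); weakly acidic conditions are used because C9–H of the dienone is vinylogously acidic and base could eliminate the C8 ester.

Step 11
Reactants: 18 (3E,7R,8S)-3-[2-(4-methylbenzenesulfonyl)hydrazinylidene]guaia-1(10),4-dien-8-yl 4-acetoxy-3-methoxybenzoate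
Product: 21 (5R,7R,8S)-guaia-1(10),3-dien-8-yl 4-acetoxy-3-methoxybenzoate, via allylic tosylhydrazine 19 (not isolated), via allylic diazene 20 (not isolated)
Conditions: 2-methyl-CBS-oxazaborolidine (20 mol %, used as whichever enantiomer delivers the (3S)-hydrazine 19), catecholborane (2.5 equiv), toluene/CH2Cl2, −40 °C; then NaOAc·3H2O, CHCl3, 60 °C
Reagents that add atoms: none
Why: Proposed new method: an oxazaborolidine-catalysed, enantioface-selective version of the catecholborane reduction of an enone tosylhydrazone, in which the Lewis-acidic ring boron binds the only imine lone pair (syn to C4, since NHTs lies on the C2 side) while the ring nitrogen activates catecholborane, so hydride is delivered through the usual six-membered array and is directed by the chosen catalyst enantiomer to the Re face of C3 (the face syn to the C8 acyloxy group) to give the (3S)-hydrazine; acetate then expels sulfinate to give the monoalkyl diazene, which loses N2 by a suprafacial retro-ene that places H on C5 on the face the nitrogen leaves and moves the double bond to C3=C4, so C5 is set R by catalyst control and the skipped diene forms under neutral conditions; the closest known chemistry is the racemic Kabalka/Myers reductive 1,3-transposition of enone sulfonylhydrazones and allylic diazenes, and the CBS reduction of enones with catecholborane.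

Step 12
Reactants: 21 (5R,7R,8S)-guaia-1(10),3-dien-8-yl 4-acetoxy-3-methoxybenzoate
Product: 22 (5R,7R,8S)-guaia-1(10),3-dien-8-yl 4-hydroxy-3-methoxybenzoate (CNP0156298.2)
Conditions: pyrrolidine (2 equiv), CH2Cl2, 0 °C; aq. NH4Cl work-up
Reagents that add atoms: none
Why: chemoselective aminolysis: the aryl acetate is far more electrophilic than the hindered secondary alkyl benzoate, and the conditions leave the doubly allylic C5–H untouched.

**Compound list**

1 | (4R)-4-benzyl-1,3-oxazolidin-2-one | O=C1N[C@H](Cc2ccccc2)CO1 | starting material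
2 | 3-methylbutanoyl chloride | CC(C)CC(Cl)=O | starting material
3 | lithium (4R)-4-benzyl-2-oxo-1,3-oxazolidin-3-ide (N-lithio oxazolidinone, formed in the flask) | [Li]N1[C@H](Cc2ccccc2)COC1=O | intermediate
4 | (4R)-4-benzyl-3-(3-methylbutanoyl)-1,3-oxazolidin-2-one | CC(C)CC(=O)N1[C@H](Cc2ccccc2)COC1=O | intermediate
5 | 1-bromobut-2-yne | CC#CCBr | starting material
6 | sodium (1Z)-1-[(4R)-4-benzyl-2-oxo-1,3-oxazolidin-3-yl]-3-methylbut-1-en-1-olate (sodium Z-enolate, formed in the flask) | CC(C)/C=C(\[O-])N1[C@H](Cc2ccccc2)COC1=O.[Na+] | intermediate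
7 | (4R)-4-benzyl-3-[(2R)-2-(propan-2-yl)hex-4-ynoyl]-1,3-oxazolidin-2-one | CC#CC[C@H](C(C)C)C(=O)N1[C@H](Cc2ccccc2)COC1=O | intermediate
8 | (2R)-2-(propan-2-yl)hex-4-yn-1-ol | CC#CC[C@H](C(C)C)CO | intermediate
9 | (2R)-2-(propan-2-yl)hex-4-ynal | CC#CC[C@H](C(C)C)C=O | intermediate
10 | 4,4,5,5-tetramethyl-2-(prop-1-yn-1-yl)-1,3,2-dioxaborolane | CC#CB1OC(C)(C)C(C)(C)O1 | starting material
11 | 4,4,5,5-tetramethyl-2-(3-methylbuta-1,3-dien-2-yl)-1,3,2-dioxaborolane | CC(=C)C(=C)B1OC(C)(C)C(C)(C)O1 | intermediate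
12 | 4,4,5,5-tetramethyl-2-{[(5S,6R)-3-methyl-6-(propan-2-yl)deca-1,2-dien-8-yn-5-yl]oxy}-1,3,2-dioxaborolane (pinacol borate ester, formed in the flask) | CC#CC[C@H](C(C)C)[C@@H](OB1OC(C)(C)C(C)(C)O1)CC(C)=C=C | intermediate
13 | (5S,6R)-3-methyl-6-(propan-2-yl)deca-1,2-dien-8-yn-5-ol | CC#CC[C@H](C(C)C)[C@@H](O)CC(C)=C=C | intermediate
14 | 4-acetoxy-3-methoxybenzoic acid | CC(=O)Oc1ccc(cc1OC)C(O)=O | starting material
15 | 4-acetoxy-3-methoxybenzoyl chloride | CC(=O)Oc1ccc(cc1OC)C(Cl)=O | intermediate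
16 | (5S,6R)-3-methyl-6-(propan-2-yl)deca-1,2-dien-8-yn-5-yl 4-acetoxy-3-methoxybenzoate | CC#CC[C@H](C(C)C)[C@@H](OC(=O)c1ccc(OC(C)=O)c(OC)c1)CC(C)=C=C | intermediate
17 | (7R,8S)-3-oxoguaia-1(10),4-dien-8-yl 4-acetoxy-3-methoxybenzoate; (5R,6S)-3,8-dimethyl-2-oxo-5-(propan-2-yl)-1,2,4,5,6,7-hexahydroazulen-6-yl ester | CC(=O)Oc1ccc(cc1OC)C(=O)O[C@H]2CC(C)=C3CC(=O)C(C)=C3C[C@@H]2C(C)C | intermediate
18 | (3E,7R,8S)-3-[2-(4-methylbenzenesulfonyl)hydrazinylidene]guaia-1(10),4-dien-8-yl 4-acetoxy-3-methoxybenzoate | CC(=O)Oc1ccc(cc1OC)C(=O)O[C@H]2CC(C)=C3C/C(=N\NS(=O)(=O)c4ccc(C)cc4)C(C)=C3C[C@@H]2C(C)C | intermediate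
19 | (3S,7R,8S)-3-[2-(4-methylbenzenesulfonyl)hydrazin-1-yl]guaia-1(10),4-dien-8-yl 4-acetoxy-3-methoxybenzoate (allylic tosylhydrazine, formed in the flask) | CC(=O)Oc1ccc(cc1OC)C(=O)O[C@H]2CC(C)=C3C[C@H](NNS(=O)(=O)c4ccc(C)cc4)C(C)=C3C[C@@H]2C(C)C | intermediate
20 | (3S,7R,8S)-3-diazenylguaia-1(10),4-dien-8-yl 4-acetoxy-3-methoxybenzoate (allylic diazene, formed in the flask) | CC(=O)Oc1ccc(cc1OC)C(=O)O[C@H]2CC(C)=C3C[C@H](N=N)C(C)=C3C[C@@H]2C(C)C | intermediate
21 | (5R,7R,8S)-guaia-1(10),3-dien-8-yl 4-acetoxy-3-methoxybenzoate; (3aR,5R,6S)-3,8-dimethyl-5-(propan-2-yl)-1,3a,4,5,6,7-hexahydroazulen-6-yl ester | CC(=O)Oc1ccc(cc1OC)C(=O)O[C@H]2CC(C)=C3CC=C(C)[C@H]3C[C@@H]2C(C)C | intermediate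
22 | (5R,7R,8S)-guaia-1(10),3-dien-8-yl 4-hydroxy-3-methoxybenzoate; (3aR,5R,6S)-3,8-dimethyl-5-(propan-2-yl)-1,3a,4,5,6,7-hexahydroazulen-6-yl 4-hydroxy-3-methoxybenzoate | COc1cc(C(=O)O[C@H]2CC(C)=C3CC=C(C)[C@H]3C[C@@H]2C(C)C)ccc1O | target

**Step count**

Total: 12 steps. Longest linear sequence: 10 steps (steps 1, 2, 3, 4, 6, 8, 9, 10, 11, 12); steps 5 and 7 are one-step branches.

**Three steps most likely to fail, with fallbacks**

Step 11 (the proposed new step). The sulfonylhydrazone may bind the oxazaborolidine poorly, or the uncatalysed catecholborane reduction may compete, either of which would give a mixture of C5 epimers. The fallback uses known chemistry, sets out from dienone 17 and returns at 21. 17 is reduced 1,2 from the Si face with (S)-2-methyl-CBS-oxazaborolidine (20 mol %) and catecholborane in toluene at −78 °C (the α-methylated alkene acts as the large group) to the allylic alcohol (3R,7R,8S)-3-hydroxyguaia-1(10),4-dien-8-yl 4-acetoxy-3-methoxybenzoate F1. Mitsunobu displacement with 2-nitrobenzenesulfonohydrazide (PPh3, diethyl azodicarboxylate, THF, −30 °C) inverts C3 and gives the sulfonylhydrazine (3S,7R,8S)-3-[1-(2-nitrobenzenesulfonyl)hydrazin-1-yl]guaia-1(10),4-dien-8-yl 4-acetoxy-3-methoxybenzoate F2. On warming to 23 °C F2 loses the sulfinic acid to give diazene 20, which extrudes N2 to 21 (Myers reductive transposition).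

Step 6. The pinacol dienylboronate is a sluggish allyl donor and the acid must override the Felkin–Anh preference of the α-branched aldehyde. The fallback sets out from 9 (with 11) and returns at 13; it uses the matched pairing and then inverts. The mirror-image acid (R)-TRIP under otherwise the same conditions gives the Felkin product (5R,6R)-3-methyl-6-(propan-2-yl)deca-1,2-dien-8-yn-5-ol F3 with high selectivity. Mitsunobu inversion (4-nitrobenzoic acid, PPh3, diisopropyl azodicarboxylate, toluene, 0 → 40 °C) gives (5S,6R)-3-methyl-6-(propan-2-yl)deca-1,2-dien-8-yn-5-yl 4-nitrobenzoate F4. Methanolysis (K2CO3, MeOH, 0 °C) releases 13.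

Step 5. Ethylene–alkyne metathesis of an internal alkynylboronate can stall, and the volatile 2-boryl diene dimerises on storage. The fallback sets out from 9, needs neither 10 nor 11, and returns at 13. Propargylation of 9 with allenylboronic acid pinacol ester under (S)-TRIP catalysis (toluene, 4 Å MS, −20 °C, hydrolytic work-up) gives (4S,5R)-5-(propan-2-yl)nona-1,7-diyn-4-ol F5. Its dianion (n-BuLi, 2.2 equiv, THF, −78 °C) is hydroxymethylated with paraformaldehyde to (5S,6R)-6-(propan-2-yl)deca-2,8-diyne-1,5-diol F6. The primary propargylic hydroxyl alone is sulfonylated (MsCl, 2,4,6-collidine, CH2Cl2, −20 °C) to (5S,6R)-5-hydroxy-6-(propan-2-yl)deca-2,8-diyn-1-yl methanesulfonate F7. Anti-SN2' methylation (MeMgBr, CuBr·SMe2, LiBr, THF, −30 °C) then gives the 1,1-disubstituted allene 13.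

**Further compounds**

F1 | step 11 | (3R,7R,8S)-3-hydroxyguaia-1(10),4-dien-8-yl 4-acetoxy-3-methoxybenzoate | CC(=O)Oc1ccc(cc1OC)C(=O)O[C@H]2CC(C)=C3C[C@@H](O)C(C)=C3C[C@@H]2C(C)C
F2 | step 11 | (3S,7R,8S)-3-[1-(2-nitrobenzenesulfonyl)hydrazin-1-yl]guaia-1(10),4-dien-8-yl 4-acetoxy-3-methoxybenzoate | CC(=O)Oc1ccc(cc1OC)C(=O)O[C@H]2CC(C)=C3C[C@H](N(N)S(=O)(=O)c4ccccc4[N+](=O)[O-])C(C)=C3C[C@@H]2C(C)C
F3 | step 6 | (5R,6R)-3-methyl-6-(propan-2-yl)deca-1,2-dien-8-yn-5-ol | CC#CC[C@H](C(C)C)[C@H](O)CC(C)=C=C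
F4 | step 6 | (5S,6R)-3-methyl-6-(propan-2-yl)deca-1,2-dien-8-yn-5-yl 4-nitrobenzoate | CC#CC[C@H](C(C)C)[C@@H](OC(=O)c1ccc(cc1)[N+](=O)[O-])CC(C)=C=C
F5 | step 5 | (4S,5R)-5-(propan-2-yl)nona-1,7-diyn-4-ol | CC#CC[C@H](C(C)C)[C@@H](O)CC#C
F6 | step 5 | (5S,6R)-6-(propan-2-yl)deca-2,8-diyne-1,5-diol | CC#CC[C@H](C(C)C)[C@@H](O)CC#CCO
F7 | step 5 | (5S,6R)-5-hydroxy-6-(propan-2-yl)deca-2,8-diyn-1-yl methanesulfonate | CC#CC[C@H](C(C)C)[C@@H](O)CC#CCOS(C)(=O)=O
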